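1. At 20 h, birch, elm and maple are read with 1.5 M substrate and 2.70 M partner, like gamma, delta and epsilon; they differ in [free catalyst].

| flask | substrate | partner | free catalyst | remark | time |
|---|---|---|---|---|---|
| gamma | 1.5 M | 2.7 M | 29 mM | run made earlier |  |
| delta | 1.5 M | 2.7 M | 48 mM | run made earlier |  |
| epsilon | 1.5 M | 2.7 M | 56 mM | run made earlier |  |
| birch | 1.5 M | 2.70 M | 55 mM |  | 20 h |
| elm | 1.5 M | 2.70 M | 46 mM |  | 20 h |
| maple | 1.5 M | 2.70 M | 38 mM |  | 20 h |

| run | time / h | catalyst intermediate B / % | target / % | substrate / % |
|---|---|---|---|---|
| gamma | 1.50 | 0.7 | 7.0 | 93.3 |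
| gamma | 4.00 | 0.4 | 15.2 | 83.2 |
| gamma | 8.00 | 0.1 | 26.4 | 71.9 |
| gamma | 20.0 | 0 | 45.3 | 54.5 |
| delta | 2.50 | 0.5 | 16.5 | 82.3 |
| delta | 8.00 | 0.9 | 41.5 | 57.6 |
| delta | 12.0 | 0.5 | 54.7 | 45.5 |
| delta | 20.0 | 0 | 67.8 | 32.9 |
| epsilon | 2.50 | 2.1 | 19.6 | 79.2 |
| epsilon | 8.00 | 0.5 | 47.5 | 51.9 |
| epsilon | 12.0 | 0.1 | 60.2 | 38.5 |
| epsilon | 20.0 | 0 | 74.1 | 25.7 |

(standard deviation of a reading: 0.5 percentage points)

1. which of these there is most of at the end, counted by the substrate in it, birch (target / catalyst intermediate B / substrate)
2. which of these there is most of at the end, counted by the substrate in it, elm (target / catalyst intermediate B / substrate)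
3. which of these there is most of at the end, counted by the substrate in it, maple (target / catalyst intermediate B / substrate)
4. final amount of the leader among these, as a percentage of the substrate charged, in birch
5. final amount of the leader among these, as a percentage of the substrate charged, in elm
6. final amount of the leader among these, as a percentage of the substrate charged, in maple

- reactions considered so far: partner + free catalyst -> catalyst intermediate A; substrate + catalyst intermediate A -> catalyst intermediate B; catalyst intermediate B <-> free catalyst + target; 2 partner -> homo dimer; partner -> decomposed reagent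

2. Take the nearest run as the large part and reckon just the correction. Define the extent as ln(substrate charged / substrate left). The catalyst slope is the gain in extent per mM of [free catalyst] between two neighbouring runs at the same time.

3. Catalyst intermediate B: it reads 0% in epsilon at 20.0 h, so target is taken as what substrate leaves.

4. The nearest reading: an error in epsilon's substrate passes straight into birch, so birch carries the scatter of 0.5 percentage points.

5. The slope: its weight grows with the distance from the nearest run. Birch lies 1.00 mM from epsilon, and maple 9.00 mM from gamma, so the slope counts for maple.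

6. The number: from delta to epsilon, the catalyst slope is 0.0309 mM⁻¹; from gamma to delta it is 0.0266 mM⁻¹.

7. My reckoning, with the slope of the bracketing pair: substrate left is 26.5% in birch, 34.7% in elm and 42.9% in maple. That leaves target at 73.5%, 65.3% and 57.1%, and in maple target still stands above substrate.

8. The forecast calls this “an interpolation in catalyst loading” and gives target as leader in each flask, at 73.4%, 65.4% and 56.6%. My maple figure is higher by 0.49 points.

9. Target leads in birch at 73.5%, in elm at 65.0% and in maple at 56.4%.

    partner + free catalyst → catalyst intermediate A (k = 1.90 L mol⁻¹ h⁻¹)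
    substrate + catalyst intermediate A → catalyst intermediate B (k = 32.0 L mol⁻¹ h⁻¹)
    catalyst intermediate B ⇌ free catalyst + target (K = 69.0 M, k = 5.20 h⁻¹)
    2 partner → homo dimer (k = 0.0310 L mol⁻¹ h⁻¹)
    partner → decomposed reagent (k = 0.0110 h⁻¹)

10. Catalyst intermediate B holds 0.260% of the substrate in birch, beside 26.2% as substrate. Birch's target moves by 6 points at 48.6 mM free catalyst; the catalyst slope of 0.0309 mM⁻¹, taken over that gap of 6.44 mM, reckons a rise in birch's substrate of 5.8 points. Stepped down 9.00 mM from birch, the same slope gives elm 34.6% substrate, and elm holds 34.7%.

The runs were generated by integration with constants of no real substance; the scatter is artificial.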